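**Strategy**

The butenolide hides a dihydroxyacetone: ring oxygen O1 on C5 and the hydroxymethyl oxygen flank C4, which is a ketone carbon once C2 and C3 are removed. C5 is then the α-carbon of that ketone, and everything rests on joining C5 to the allylic CH2 of the side chain. In one operation the lithium azaenolate of the RAMP hydrazone of 2,2-dimethyl-1,3-dioxan-5-one is alkylated with the complete (2E,6E) side chain as its primary allylic bromide: this forms the bond, sets the only stereocentre (R) under auxiliary control and keeps both alkene geometries. Unmasking and a Wittig lactonisation with Ph3P=C=C=O then close the ring.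

Key step: step 8

Assumption: the sense of induction in step 8 is taken from the established behaviour of this hydrazone class (the SAMP hydrazone of 2,2-dimethyl-1,3-dioxan-5-one gives the (S)-4-alkyl ketone, so RAMP is chosen for (R)). Compounds 1, 6, 13 and 14 are taken as commercial.

**Route**

Step 1
Reactants: 1 dihydro-β-ionone, 4-(2,6,6-trimethylcyclohex-1-en-1-yl)butan-2-one
Product: 3 2-(but-3-yn-1-yl)-1,3,3-trimethylcyclohex-1-ene, via enol phosphate 2 (not isolated)
Conditions: LiN(iPr)2, THF, −78 °C; ClP(O)(OEt)2, −78 °C to rt; then LiN(iPr)2 (2.3 equiv), THF, −78 °C to rt; H2O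
Reagents that add atoms: none
Why: Kinetic deprotonation at the methyl group, O-phosphorylation and base-induced β-elimination of diethyl phosphate from the terminal enol phosphate should give the terminal alkyne (Negishi alkyne synthesis from methyl ketones); the tetrasubstituted ring alkene is inert.

Step 2
Reactants: 3 2-(but-3-yn-1-yl)-1,3,3-trimethylcyclohex-1-ene
Product: 5 (E)-1,3,3-trimethyl-2-(3-methylhexa-3,5-dien-1-yl)cyclohex-1-ene, via alkenyldimethylalane 4 (not isolated)
Conditions: Me3Al (2 equiv), Cp2ZrCl2 (0.25 equiv), CH2Cl2, 0 °C to rt; then vinyl bromide, Pd(PPh3)4 (5 mol %), ZnCl2, THF, rt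
Reagents that add atoms: trimethylaluminium C[Al](C)C; vinyl bromide C=CBr
Why: Zirconium-catalysed methylalumination (Negishi carboalumination) adds CH3 and Al syn across the alkyne with Al at the terminus, which fixes the E trisubstituted alkene, and the alkenylalane should couple with vinyl bromide at zerovalent palladium with retention (Negishi coupling).

Step 3
Reactants: 6 but-2-yne-1,4-diol
Product: 7 4-(tert-butyldiphenylsilyloxy)but-2-yn-1-ol
Conditions: 6 (3 equiv), TBDPSCl (1 equiv), imidazole, DMF, 0 °C to rt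
Reagents that add atoms: tert-butyl(chloro)diphenylsilane CC(C)(C)[Si](Cl)(c1ccccc1)c1ccccc1
Why: Statistical monosilylation of a symmetric diol used in excess should give mainly the mono ether, and the excess diol is washed out with water.

Step 4
Reactants: 7 4-(tert-butyldiphenylsilyloxy)but-2-yn-1-ol
Product: 9 (Z)-4-(tert-butyldiphenylsilyloxy)-3-iodobut-2-en-1-ol, via cyclic alkenylalanate 8 (not isolated)
Conditions: NaAlH2(OCH2CH2OMe)2 (Red-Al, 1.6 equiv), THF, 0 °C; EtOAc; then I2, THF, −78 to 0 °C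
Reagents that add atoms: iodine II
Why: Alkoxide-directed trans-hydroalumination of the propargylic alcohol delivers hydride to C2 and aluminium to C3 in a five-membered oxaaluminacycle, and iodinolysis with retention should give the Z 3-iodo allylic alcohol; the low temperature is meant to suppress β-elimination of silanolate to an allene.

Step 5
Reactants: 5 (E)-1,3,3-trimethyl-2-(3-methylhexa-3,5-dien-1-yl)cyclohex-1-ene; 9 (Z)-4-(tert-butyldiphenylsilyloxy)-3-iodobut-2-en-1-ol
Product: 11 (2E,6E)-3-[(tert-butyldiphenylsilyloxy)methyl]-7-methyl-9-(2,6,6-trimethylcyclohex-1-en-1-yl)nona-2,6-dien-1-ol, via homoallyl-9-BBN 10 (not isolated)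
Conditions: 9-BBN-H, THF, 0 °C to rt; then 9, Pd(dppf)Cl2 (5 mol %), AsPh3, Cs2CO3, DMF/H2O, rt
Reagents that add atoms: none
Why: 9-BBN should add only to the terminal monosubstituted alkene of the diene (anti-Markovnikov), the tri- and tetrasubstituted alkenes being inert, and the B-alkyl Suzuki–Miyaura coupling replaces iodine with retention, which places the new chain cis to the CH2OH terminus (2E).

Step 6
Reactants: 11 (2E,6E)-3-[(tert-butyldiphenylsilyloxy)methyl]-7-methyl-9-(2,6,6-trimethylcyclohex-1-en-1-yl)nona-2,6-dien-1-ol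
Product: 12 (2E,6E)-1-bromo-3-[(tert-butyldiphenylsilyloxy)methyl]-7-methyl-9-(2,6,6-trimethylcyclohex-1-en-1-yl)nona-2,6-diene
Conditions: CBr4, PPh3, CH2Cl2, 0 °C
Reagents that add atoms: carbon tetrabromide BrC(Br)(Br)Br
Why: Appel bromination of a primary allylic alcohol proceeds by SN2 at the CH2 carbon, so the alkene geometry and position should be kept.

Step 7
Reactants: 13 2,2-dimethyl-1,3-dioxan-5-one; 14 RAMP, (R)-1-amino-2-(methoxymethyl)pyrrolidine
Product: 15 RAMP hydrazone of 2,2-dimethyl-1,3-dioxan-5-one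
Conditions: benzene, reflux, Dean–Stark trap
Reagents that add atoms: none
Why: Hydrazone condensation with removal of water; the ketone is symmetric, so no C=N isomers arise.

Step 8
Reactants: 15 RAMP hydrazone of 2,2-dimethyl-1,3-dioxan-5-one; 12 (2E,6E)-1-bromo-3-[(tert-butyldiphenylsilyloxy)methyl]-7-methyl-9-(2,6,6-trimethylcyclohex-1-en-1-yl)nona-2,6-diene
Product: 17 RAMP hydrazone of (4R)-4-[(2E,6E)-3-[(tert-butyldiphenylsilyloxy)methyl]-7-methyl-9-(2,6,6-trimethylcyclohex-1-en-1-yl)nona-2,6-dien-1-yl]-2,2-dimethyl-1,3-dioxan-5-one (C=N geometry not defined), via lithium azaenolate 16 (not isolated)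
Conditions: 15 (1.5 equiv), t-BuLi (1.45 equiv), THF, −78 °C, 2 h; then 12 (1.0 equiv), −100 °C to rt
Reagents that add atoms: none
Why: tert-Butyllithium removes one α-proton of 15 to give the lithium azaenolate 16, whose lithium is chelated by the methoxymethyl arm, and this carbon nucleophile displaces bromide from the primary allylic carbon of 12 by SN2, forming the bond between the future butenolide C5 and the side-chain CH2. The closest known reaction type is the Enders SAMP/RAMP hydrazone α-alkylation of 2,2-dimethyl-1,3-dioxan-5-one with allylic halides. No ring is closed. The new stereocentre (R) is controlled by the (R)-methoxymethylpyrrolidine auxiliary, which in the rigid chelated azaenolate leaves one diastereotopic face open to the electrophile. The step needs SN2 over SN2′ regioselectivity, which the fully substituted γ-carbon of 12 should secure, and monoalkylation, which the substoichiometric base should secure. Neither alkene is touched, so both E geometries should be carried through.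

Step 9
Reactants: 17 alkylated RAMP hydrazone
Product: 18 (4R)-4-[(2E,6E)-3-[(tert-butyldiphenylsilyloxy)methyl]-7-methyl-9-(2,6,6-trimethylcyclohex-1-en-1-yl)nona-2,6-dien-1-yl]-2,2-dimethyl-1,3-dioxan-5-one
Conditions: saturated aqueous oxalic acid, Et2O, rt
Reagents that add atoms: water O
Why: Mild two-phase hydrolysis of the hydrazone removes RAMP into the aqueous phase as its oxalate and should leave the α-stereocentre, the acetonide, the TBDPS ether and the alkenes intact.

Step 10
Reactants: 18 (4R)-4-alkyl-2,2-dimethyl-1,3-dioxan-5-one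
Product: 19 (3R,5E,9E)-6-[(tert-butyldiphenylsilyloxy)methyl]-1,3-dihydroxy-10-methyl-12-(2,6,6-trimethylcyclohex-1-en-1-yl)dodeca-5,9-dien-2-one
Conditions: 1 M aqueous HCl, THF, 0 °C to rt; crude product used at once
Reagents that add atoms: none
Why: Acid-catalysed hydrolysis of the isopropylidene acetal under dilute, cold conditions should spare the TBDPS ether and the alkenes, and direct use of the diol ketone limits enediol isomerisation.

Step 11
Reactants: 19 (3R)-1,3-dihydroxy ketone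
Product: 20 (3R,5E,9E)-1-(tert-butyldimethylsilyloxy)-6-[(tert-butyldiphenylsilyloxy)methyl]-3-hydroxy-10-methyl-12-(2,6,6-trimethylcyclohex-1-en-1-yl)dodeca-5,9-dien-2-one
Conditions: TBSCl (1.05 equiv), imidazole, CH2Cl2, −20 to 0 °C
Reagents that add atoms: tert-butyl(chloro)dimethylsilane CC(C)(C)[Si](C)(C)Cl
Why: The primary hydroxyl should be silylated much faster than the secondary α-hydroxyl, which leaves only the C3 oxygen free for lactone formation.

Step 12
Reactants: 20 (3R)-3-hydroxy-1-silyloxy ketone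
Product: 22 (5R)-4-[(tert-butyldimethylsilyloxy)methyl]-5-[(2E,6E)-3-[(tert-butyldiphenylsilyloxy)methyl]-7-methyl-9-(2,6,6-trimethylcyclohex-1-en-1-yl)nona-2,6-dien-1-yl]furan-2(5H)-one, via phosphoranylidene acetate 21 (not isolated)
Conditions: Ph3P=C=C=O (1.5 equiv), toluene, 80 °C
Reagents that add atoms: (triphenylphosphoranylidene)ketene O=C=C=P(c1ccccc1)(c1ccccc1)c1ccccc1
Why: The free hydroxyl adds to the ketenylidene ylide to give an ester-stabilised ylide, which closes the butenolide by intramolecular Wittig reaction with the adjacent ketone; the weakly basic ylide should leave the stereocentre untouched.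

Step 13
Reactants: 22 bis-silylated butenolide
Product: 23 (6E)-neomanoalide, (5R)-4-(hydroxymethyl)-5-[(2E,6E)-3-(hydroxymethyl)-7-methyl-9-(2,6,6-trimethylcyclohex-1-en-1-yl)nona-2,6-dien-1-yl]furan-2(5H)-one
Conditions: HF·pyridine, pyridine, THF, 0 °C to rt
Reagents that add atoms: none
Why: Fluoride cleaves both silyl ethers under buffered, weakly acidic conditions that should not deprotonate C5 of the butenolide, so the configuration is kept.

**Compound list**

1 | dihydro-β-ionone, 4-(2,6,6-trimethylcyclohex-1-en-1-yl)butan-2-one | CC(=O)CCC1=C(C)CCCC1(C)C | starting material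
2 | diethyl 4-(2,6,6-trimethylcyclohex-1-en-1-yl)but-1-en-2-yl phosphate | CCOP(=O)(OCC)OC(=C)CCC1=C(C)CCCC1(C)C | intermediate (not isolated)
3 | 2-(but-3-yn-1-yl)-1,3,3-trimethylcyclohex-1-ene | C#CCCC1=C(C)CCCC1(C)C | intermediate
4 | (E)-dimethyl[2-methyl-4-(2,6,6-trimethylcyclohex-1-en-1-yl)but-1-en-1-yl]alane | C[Al](C)/C=C(\C)CCC1=C(C)CCCC1(C)C | intermediate (not isolated)
5 | (E)-1,3,3-trimethyl-2-(3-methylhexa-3,5-dien-1-yl)cyclohex-1-ene | C=C/C=C(\C)CCC1=C(C)CCCC1(C)C | intermediate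
6 | but-2-yne-1,4-diol | OCC#CCO | starting material
7 | 4-(tert-butyldiphenylsilyloxy)but-2-yn-1-ol | OCC#CCO[Si](c1ccccc1)(c1ccccc1)C(C)(C)C | intermediate
8 | sodium 2,2-bis(2-methoxyethoxy)-3-[(tert-butyldiphenylsilyloxy)methyl]-2,5-dihydro-1,2-oxaaluminol-2-uide (cyclic alkenylalanate) | [Na+].COCCO[Al-]1(OCCOC)OCC=C1CO[Si](c1ccccc1)(c1ccccc1)C(C)(C)C | intermediate (not isolated)
9 | (Z)-4-(tert-butyldiphenylsilyloxy)-3-iodobut-2-en-1-ol | OC/C=C(\I)CO[Si](c1ccccc1)(c1ccccc1)C(C)(C)C | intermediate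
10 | 9-[(E)-4-methyl-6-(2,6,6-trimethylcyclohex-1-en-1-yl)hex-3-en-1-yl]-9-borabicyclo[3.3.1]nonane | CC1=C(CC/C(C)=C/CCB2C3CCCC2CCC3)C(C)(C)CCC1 | intermediate (not isolated)
11 | (2E,6E)-3-[(tert-butyldiphenylsilyloxy)methyl]-7-methyl-9-(2,6,6-trimethylcyclohex-1-en-1-yl)nona-2,6-dien-1-ol | CC1=C(CC/C(C)=C/CC/C(=C\CO)CO[Si](c2ccccc2)(c2ccccc2)C(C)(C)C)C(C)(C)CCC1 | intermediate
12 | (2E,6E)-1-bromo-3-[(tert-butyldiphenylsilyloxy)methyl]-7-methyl-9-(2,6,6-trimethylcyclohex-1-en-1-yl)nona-2,6-diene | CC1=C(CC/C(C)=C/CC/C(=C\CBr)CO[Si](c2ccccc2)(c2ccccc2)C(C)(C)C)C(C)(C)CCC1 | intermediate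
13 | 2,2-dimethyl-1,3-dioxan-5-one | CC1(C)OCC(=O)CO1 | starting material
14 | RAMP, (R)-1-amino-2-(methoxymethyl)pyrrolidine | COC[C@H]1CCCN1N | starting material
15 | RAMP hydrazone of 2,2-dimethyl-1,3-dioxan-5-one | CC1(C)OCC(=NN2CCC[C@@H]2COC)CO1 | intermediate
16 | lithium azaenolate of 15 | [Li]N(N1CCC[C@@H]1COC)C1=COC(C)(C)OC1 | intermediate (not isolated)
17 | RAMP hydrazone of (4R)-4-[(2E,6E)-3-[(tert-butyldiphenylsilyloxy)methyl]-7-methyl-9-(2,6,6-trimethylcyclohex-1-en-1-yl)nona-2,6-dien-1-yl]-2,2-dimethyl-1,3-dioxan-5-one | CC1=C(CC/C(C)=C/CC/C(=C\C[C@H]2OC(C)(C)OCC2=NN2CCC[C@@H]2COC)CO[Si](c2ccccc2)(c2ccccc2)C(C)(C)C)C(C)(C)CCC1 | intermediate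
18 | (4R)-4-[(2E,6E)-3-[(tert-butyldiphenylsilyloxy)methyl]-7-methyl-9-(2,6,6-trimethylcyclohex-1-en-1-yl)nona-2,6-dien-1-yl]-2,2-dimethyl-1,3-dioxan-5-one | CC1=C(CC/C(C)=C/CC/C(=C\C[C@H]2OC(C)(C)OCC2=O)CO[Si](c2ccccc2)(c2ccccc2)C(C)(C)C)C(C)(C)CCC1 | intermediate
19 | (3R,5E,9E)-6-[(tert-butyldiphenylsilyloxy)methyl]-1,3-dihydroxy-10-methyl-12-(2,6,6-trimethylcyclohex-1-en-1-yl)dodeca-5,9-dien-2-one | CC1=C(CC/C(C)=C/CC/C(=C\C[C@@H](O)C(=O)CO)CO[Si](c2ccccc2)(c2ccccc2)C(C)(C)C)C(C)(C)CCC1 | intermediate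
20 | (3R,5E,9E)-1-(tert-butyldimethylsilyloxy)-6-[(tert-butyldiphenylsilyloxy)methyl]-3-hydroxy-10-methyl-12-(2,6,6-trimethylcyclohex-1-en-1-yl)dodeca-5,9-dien-2-one | CC1=C(CC/C(C)=C/CC/C(=C\C[C@@H](O)C(=O)CO[Si](C)(C)C(C)(C)C)CO[Si](c2ccccc2)(c2ccccc2)C(C)(C)C)C(C)(C)CCC1 | intermediate
21 | (triphenylphosphoranylidene)acetate ester of 20 at O3 | CC1=C(CC/C(C)=C/CC/C(=C\C[C@@H](OC(=O)C=P(c2ccccc2)(c2ccccc2)c2ccccc2)C(=O)CO[Si](C)(C)C(C)(C)C)CO[Si](c2ccccc2)(c2ccccc2)C(C)(C)C)C(C)(C)CCC1 | intermediate (not isolated)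
22 | (5R)-4-[(tert-butyldimethylsilyloxy)methyl]-5-[(2E,6E)-3-[(tert-butyldiphenylsilyloxy)methyl]-7-methyl-9-(2,6,6-trimethylcyclohex-1-en-1-yl)nona-2,6-dien-1-yl]furan-2(5H)-one | CC1=C(CC/C(C)=C/CC/C(=C\C[C@H]2OC(=O)C=C2CO[Si](C)(C)C(C)(C)C)CO[Si](c2ccccc2)(c2ccccc2)C(C)(C)C)C(C)(C)CCC1 | intermediate
23 | (6E)-neomanoalide | CC1=C(CC/C(C)=C/CC/C(=C\C[C@H]2OC(=O)C=C2CO)CO)C(C)(C)CCC1 | target

**Step count**

Total: 13 steps. Longest linear sequence: 10 steps (steps 1, 2, 5, 6, 8, 9, 10, 11, 12, 13 from dihydro-β-ionone).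

**Steps most likely to fail, with fallbacks**

Step 8. The azaenolate may act as a base toward the advanced bromide (1,4-elimination of HBr) or alkylate sluggishly because this electrophile cannot be used in excess, so that the costly fragment is consumed unproductively. The fallback sets out from 9 and comes back to the route at 17; it changes the order of assembly. Alcohol 9 is brominated (CBr4, PPh3, CH2Cl2, 0 °C) to tert-butyl{[(2Z)-4-bromo-2-iodobut-2-en-1-yl]oxy}diphenylsilane F1, a small electrophile that can be used in excess. Alkylation of azaenolate 16 with it under the conditions of step 8 should give the RAMP hydrazone of (4R)-4-[(2Z)-4-(tert-butyldiphenylsilyloxy)-3-iodobut-2-en-1-yl]-2,2-dimethyl-1,3-dioxan-5-one F2. The terpenoid tail is then attached by B-alkyl Suzuki–Miyaura coupling of borane 10 (made from 5 as in step 5) with this iodide (Pd(dppf)Cl2, AsPh3, Cs2CO3, DMF/H2O, rt), which should give 17.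

Step 10. Aqueous acid may cause enediol isomerisation or epimerisation of the free dihydroxy ketone, partial loss of the TBDPS ether or cyclisation of the polyene. The fallback sets out from 12 and comes back at 19; it reaches the same diol ketone under neutral oxidative conditions with a different chiral controller. (4S)-4-Benzyl-3-[(4-methoxybenzyloxy)acetyl]oxazolidin-2-one F3 is made from (S)-4-benzyloxazolidin-2-one (n-BuLi, then (4-methoxybenzyloxy)acetyl chloride). Its sodium enolate (NaN(SiMe3)2, THF, −78 °C) is alkylated with 12 (Evans glycolate alkylation; the benzyl group shields one face of the chelated Z-enolate) and should give (4S)-4-benzyl-3-[(2R,4E,8E)-5-[(tert-butyldiphenylsilyloxy)methyl]-2-(4-methoxybenzyloxy)-9-methyl-11-(2,6,6-trimethylcyclohex-1-en-1-yl)undeca-4,8-dienoyl]oxazolidin-2-one F4. Transamidation (Me(MeO)NH·HCl, Me3Al, CH2Cl2, 0 °C) should give the corresponding N-methoxy-N-methylamide F5. Addition of PMBOCH2Li (from Bu3SnCH2OPMB and n-BuLi, THF, −78 °C) should give (3R,5E,9E)-6-[(tert-butyldiphenylsilyloxy)methyl]-1,3-bis(4-methoxybenzyloxy)-10-methyl-12-(2,6,6-trimethylcyclohex-1-en-1-yl)dodeca-5,9-dien-2-one F6. Both PMB ethers are then removed with DDQ in CH2Cl2/pH 7 buffer to give 19, which is silylated at once as in step 11.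

Step 12. The hindered secondary hydroxyl may add slowly to the ylide, and heating may epimerise the α-stereocentre before ring closure. The fallback sets out from 20 and comes back at 22; it separates acylation from ring closure and runs both at or below room temperature. The hydroxyl is esterified with diethylphosphonoacetic acid (DCC, cat. DMAP, CH2Cl2, 0 °C) to (3R,5E,9E)-1-(tert-butyldimethylsilyloxy)-6-[(tert-butyldiphenylsilyloxy)methyl]-10-methyl-2-oxo-12-(2,6,6-trimethylcyclohex-1-en-1-yl)dodeca-5,9-dien-3-yl (diethoxyphosphoryl)acetate F7. Intramolecular Horner–Wadsworth–Emmons reaction under Masamune–Roush conditions (LiCl, iPr2NEt, MeCN, rt) should then close the butenolide to 22.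

**Further compounds**

F1 | step 8 | tert-butyl{[(2Z)-4-bromo-2-iodobut-2-en-1-yl]oxy}diphenylsilane | BrC/C=C(\I)CO[Si](c1ccccc1)(c1ccccc1)C(C)(C)C
F2 | step 8 | RAMP hydrazone of (4R)-4-[(2Z)-4-(tert-butyldiphenylsilyloxy)-3-iodobut-2-en-1-yl]-2,2-dimethyl-1,3-dioxan-5-one | COC[C@H]1CCCN1N=C1COC(C)(C)O[C@@H]1C/C=C(\I)CO[Si](c1ccccc1)(c1ccccc1)C(C)(C)C
F3 | step 10 | (4S)-4-benzyl-3-[(4-methoxybenzyloxy)acetyl]oxazolidin-2-one | COc1ccc(COCC(=O)N2C(=O)OC[C@@H]2Cc2ccccc2)cc1
F4 | step 10 | (4S)-4-benzyl-3-[(2R,4E,8E)-5-[(tert-butyldiphenylsilyloxy)methyl]-2-(4-methoxybenzyloxy)-9-methyl-11-(2,6,6-trimethylcyclohex-1-en-1-yl)undeca-4,8-dienoyl]oxazolidin-2-one | CC1=C(CC/C(C)=C/CC/C(=C\C[C@@H](OCc2ccc(OC)cc2)C(=O)N2C(=O)OC[C@@H]2Cc2ccccc2)CO[Si](c2ccccc2)(c2ccccc2)C(C)(C)C)C(C)(C)CCC1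
F5 | step 10 | (2R,4E,8E)-5-[(tert-butyldiphenylsilyloxy)methyl]-N-methoxy-2-(4-methoxybenzyloxy)-N,9-dimethyl-11-(2,6,6-trimethylcyclohex-1-en-1-yl)undeca-4,8-dienamide | CC1=C(CC/C(C)=C/CC/C(=C\C[C@@H](OCc2ccc(OC)cc2)C(=O)N(C)OC)CO[Si](c2ccccc2)(c2ccccc2)C(C)(C)C)C(C)(C)CCC1
F6 | step 10 | (3R,5E,9E)-6-[(tert-butyldiphenylsilyloxy)methyl]-1,3-bis(4-methoxybenzyloxy)-10-methyl-12-(2,6,6-trimethylcyclohex-1-en-1-yl)dodeca-5,9-dien-2-one | CC1=C(CC/C(C)=C/CC/C(=C\C[C@@H](OCc2ccc(OC)cc2)C(=O)COCc2ccc(OC)cc2)CO[Si](c2ccccc2)(c2ccccc2)C(C)(C)C)C(C)(C)CCC1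
F7 | step 12 | (3R,5E,9E)-1-(tert-butyldimethylsilyloxy)-6-[(tert-butyldiphenylsilyloxy)methyl]-10-methyl-2-oxo-12-(2,6,6-trimethylcyclohex-1-en-1-yl)dodeca-5,9-dien-3-yl (diethoxyphosphoryl)acetate | CC1=C(CC/C(C)=C/CC/C(=C\C[C@@H](OC(=O)CP(=O)(OCC)OCC)C(=O)CO[Si](C)(C)C(C)(C)C)CO[Si](c2ccccc2)(c2ccccc2)C(C)(C)C)C(C)(C)CCC1
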